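**Retrosynthetic overview**
- Numbering: C1 = lactone β-carbon (ring fusion), C2 = lactone γ-carbon (O), then round the 14-membered ring C3=C4(CH3), C5, C6, C7=C8(CH3), C9(OAc), C10, C11=C12(CH3), C13, C14; C15 = lactone α-carbon, C16 = exocyclic CH2, C17 = lactone C=O.
- Last ring disconnection: the C12–C13 bond of the 14-membered ring, made by a titanium-mediated reductive alkyne–alkene coupling of a 2-butynyl group (C10–C11≡C12–CH3) with a vinyl group (C13=C14 on C1) in an acyclic, ester-free precursor.
- Enabling feature: O–C2 is homoallylic to that vinyl group (O–C2–C1–C14=C13). The C2 titanium alkoxide therefore holds the metal in a five-membered oxatitanacycle fused to a titanacyclopentene (Ti–C11=C12–C13–C14); these two temporary rings template the 14-ring closure, fix the E-C11=C12 geometry and are removed by protonolysis.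
- Precursor assembly: C2–C9 from geranyl acetate; C9–C10 by catalytic asymmetric propargylation (sets C9); C1–C2 by syn-selective asymmetric allylboration with a (Z)-allylboronate (sets C1 and C2, brings in the vinyl group and the directing hydroxyl).
- Ring order: 14-membered carbocycle (step 11), then the γ-lactone by oxidative lactonisation (step 12); exocyclic methylene and C9 acetate last.

Key step: step 11

Remark: (R)-TRIP is assumed to direct both boronate additions (steps 3 and 10) to the Re face of the enals, as it does for aryl aldehydes; if the sense is opposite, the (S)-acid is used.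

**Route**

Step 1
Reactants: 1 geranyl acetate
Product: 2 (2E,6E)-8-hydroxy-3,7-dimethylocta-2,6-dien-1-yl acetate
Conditions: SeO2 (0.1 equiv), t-BuOOH (3 equiv), salicylic acid (0.1 equiv), CH2Cl2, rt
Reagents that add atoms: tert-butyl hydroperoxide, CC(C)(C)OO
Why: Catalytic SeO2 allylic oxidation (Riley oxidation, ene reaction then [2,3]-shift) should hydroxylate the (E)-methyl group of the electron-richer distal trisubstituted alkene, the proximal alkene being deactivated by the allylic acetate; no stereocentre is formed.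

Step 2
Reactants: 2 (2E,6E)-8-hydroxy-3,7-dimethylocta-2,6-dien-1-yl acetate
Product: 3 (2E,6E)-3,7-dimethyl-8-oxoocta-2,6-dien-1-yl acetate
Conditions: activated MnO2 (15 equiv), CH2Cl2, rt
Reagents that add atoms: none
Why: MnO2 oxidation of a primary allylic alcohol should give the (E)-enal without touching the acetate, and any aldehyde already formed in step 1 converges here.

Step 3
Reactants: 3 (2E,6E)-3,7-dimethyl-8-oxoocta-2,6-dien-1-yl acetate; 4 allenylboronic acid pinacol ester
Product: 5 (2E,6E,8R)-8-hydroxy-3,7-dimethylundeca-2,6-dien-10-yn-1-yl acetate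
Conditions: (R)-TRIP phosphoric acid (10 mol %), 4 Å MS, cyclohexane, 0 °C → rt; aq. NaHCO3
Reagents that add atoms: none
Why: Chiral phosphoric acid-catalysed propargylboration (SE2' addition of the allenylboronate through a closed six-membered transition state) should give only the homopropargylic alcohol, the catalyst directing attack to the Re face of the enal and so setting C9 (8R in 5).

Step 4
Reactants: 5 (2E,6E,8R)-8-hydroxy-3,7-dimethylundeca-2,6-dien-10-yn-1-yl acetate
Product: 6 (2E,6E,8R)-8-(tert-butyldimethylsilyloxy)-3,7-dimethylundeca-2,6-dien-10-yn-1-yl acetate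
Conditions: TBSCl, imidazole, DMF, rt
Reagents that add atoms: tert-butyldimethylsilyl chloride, CC(C)(C)[Si](C)(C)Cl
Why: Imidazole-promoted O-silylation of the secondary alcohol proceeds at oxygen only, so C9 keeps its configuration.

Step 5
Reactants: 6 (2E,6E,8R)-8-(tert-butyldimethylsilyloxy)-3,7-dimethylundeca-2,6-dien-10-yn-1-yl acetate
Product: 7 (2E,6E,8R)-8-(tert-butyldimethylsilyloxy)-3,7-dimethylundeca-2,6-dien-10-yn-1-ol
Conditions: K2CO3 (0.5 equiv), MeOH, 0 °C → rt
Reagents that add atoms: none
Why: Base-catalysed transesterification (methanolysis) should remove the primary allylic acetate while the silyl ether and the terminal alkyne survive.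

Step 6
Reactants: 7 (2E,6E,8R)-8-(tert-butyldimethylsilyloxy)-3,7-dimethylundeca-2,6-dien-10-yn-1-ol
Product: 8 (2E,6E,8R)-8-(tert-butyldimethylsilyloxy)-3,7-dimethyldodeca-2,6-dien-10-yn-1-ol
Conditions: n-BuLi (2.1 equiv), THF, −78 → 0 °C; MeI (1.3 equiv), 0 °C → rt; H2O
Reagents that add atoms: iodomethane, CI
Why: Acetylide alkylation (SN2 on iodomethane) of the alkoxide/acetylide dianion should occur at carbon, because the lithium alkoxide is a much poorer nucleophile toward MeI in THF.

Step 7
Reactants: 8 (2E,6E,8R)-8-(tert-butyldimethylsilyloxy)-3,7-dimethyldodeca-2,6-dien-10-yn-1-ol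
Product: 9 (2E,6E,8R)-8-(tert-butyldimethylsilyloxy)-3,7-dimethyldodeca-2,6-dien-10-ynal
Conditions: activated MnO2 (15 equiv), CH2Cl2, rt
Reagents that add atoms: none
Why: MnO2 oxidation of the primary allylic alcohol should give the (E)-enal and leave the silyl ether and the internal alkyne untouched.

Step 8
Reactants: 10 (2E)-penta-2,4-dien-1-ol
Product: 11 triethyl[(2E)-penta-2,4-dien-1-yloxy]silane
Conditions: Et3SiCl, imidazole, CH2Cl2, 0 °C
Reagents that add atoms: chlorotriethylsilane, CC[Si](Cl)(CC)CC
Why: Imidazole-promoted O-silylation of a primary alcohol is fast and leaves the diene unchanged.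

Step 9
Reactants: 11 triethyl[(2E)-penta-2,4-dien-1-yloxy]silane
Product: 12 triethyl{[(3Z)-5-(4,4,5,5-tetramethyl-1,3,2-dioxaborolan-2-yl)pent-3-en-1-yl]oxy}silane
Conditions: Ni(cod)2 (2.5 mol %), PCy3 (2.5 mol %), HBpin (1.05 equiv), toluene, rt
Reagents that add atoms: pinacolborane, [H]B1OC(C)(C)C(C)(C)O1
Why: Nickel-catalysed 1,4-hydroboration of the 1,3-diene should place boron on the unsubstituted terminus and hydrogen on the substituted one through an allylnickel boryl formed from the s-cis diene, which fixes the Z geometry of the allylboronate.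

Step 10
Reactants: 9 (2E,6E,8R)-8-(tert-butyldimethylsilyloxy)-3,7-dimethyldodeca-2,6-dien-10-ynal; 12 triethyl{[(3Z)-5-(4,4,5,5-tetramethyl-1,3,2-dioxaborolan-2-yl)pent-3-en-1-yl]oxy}silane
Product: 13 (3S,4R,5E,9E,11R)-11-(tert-butyldimethylsilyloxy)-6,10-dimethyl-3-[2-(triethylsilyloxy)ethyl]pentadeca-1,5,9-trien-13-yn-4-ol
Conditions: (R)-TRIP phosphoric acid (10 mol %), 4 Å MS, toluene, −30 °C → rt; aq. NaHCO3
Reagents that add atoms: none
Why: Chiral phosphoric acid-catalysed allylboration through a closed chair-like six-membered transition state should turn the Z geometry of 12 into the syn relationship between the C2 hydroxyl and the C1 side chain (the trans relationship of the later lactone), while the catalyst directs attack to the Re face of the enal and so sets C1 and C2 independently of the remote C9 centre.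

Step 11
Reactants: 13 (3S,4R,5E,9E,11R)-11-(tert-butyldimethylsilyloxy)-6,10-dimethyl-3-[2-(triethylsilyloxy)ethyl]pentadeca-1,5,9-trien-13-yn-4-ol
Product: 17 (3E,7E,11E)-9-(tert-butyldimethylsilyloxy)-1-(2-hydroxyethyl)-4,8,12-trimethylcyclotetradeca-3,7,11-trien-2-ol, via titanium alkoxide 14 (not isolated), via titanacycle 15 (not isolated), via macrocyclic triethylsilyl ether 16 (not isolated)
Conditions: Ti(OiPr)4 (1.0 equiv), toluene, rt, then i-PrOH removed in vacuo; toluene–Et2O (0.002 M), c-C5H9MgCl (2.1 equiv), −78 → −30 °C, 4 h, then 0 °C; AcOH–THF–H2O (3:1:1), rt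
Reagents that add atoms: none
Why: Proposed new method: two equivalents of c-C5H9MgCl should reduce titanium alkoxide 14 to a divalent titanium centre which, while held on the C2 oxygen, binds the C11≡C12 alkyne and then takes the homoallylic C13=C14 vinyl group into its less hindered Ti–C12 bond, so that the terminal alkene carbon C13 bonds to C12 and titanium ends on C14 and C11 in titanacycle 15. The closest known reaction types are the intermolecular alkoxide-directed titanium-mediated reductive cross-coupling of internal alkynes with homoallylic alkoxides and the intramolecular enyne cyclisation with Ti(OiPr)4 and Grignard reagents; only the macrocyclic mode is new. The 14-membered carbocycle closes in endo mode at the alkyne (both alkyne carbons in the ring) and through the terminal carbon of the alkene, while the two temporary five-membered rings, the titanacyclopentene (Ti–C11=C12–C13–C14) and the oxatitanacycle (Ti–O–C2–C1–C14), template the closure and are then cleaved by protonolysis, the same aqueous acid removing the primary triethylsilyl ether of 16. No lasting stereocentre is created (Ti–C14 becomes CH2), but the C11=C12 bond is fixed as E because titanium and C13 add syn across the alkyne and hydrogen replaces titanium on C11 with retention. The step needs C12 over C11 regioselectivity (secured by the small methyl group on C12 against the β-branched C10 side and by the lower strain of a 14- over a 13-membered ring), site selectivity for the vinyl group over the two trisubstituted alkenes (secured by the five-membered alkoxide chelate and their higher substitution, which also disfavours allylic C2–O transposition because that would need a quaternary centre at C4), and cyclisation over oligomerisation (secured by high dilution). Esters would not survive the low-valent titanium reagent, which is why the lactone and the acetate are built afterwards.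

Step 12
Reactants: 17 (3E,7E,11E)-9-(tert-butyldimethylsilyloxy)-1-(2-hydroxyethyl)-4,8,12-trimethylcyclotetradeca-3,7,11-trien-2-ol
Product: 18 trans-fused γ-lactone (C2–O–C17(=O)–C15H2–C1) with OTBS at C9
Conditions: TEMPO (0.2 equiv), PhI(OAc)2 (2.5 equiv), CH2Cl2, rt
Reagents that add atoms: none
Why: TEMPO/PhI(OAc)2 oxidative lactonisation should oxidise the unhindered primary alcohol much faster than the secondary allylic C2 alcohol, the hydroxy aldehyde closing to the five-membered lactol that is oxidised on to the lactone with C1 and C2 untouched.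

Step 13
Reactants: 18 trans-fused γ-lactone with OTBS at C9
Product: 21 α-methylene lactone with OTBS at C9, via Mannich base 19 (not isolated), via ammonium iodide 20 (not isolated)
Conditions: LiN(iPr)2 (1.2 equiv), THF, −78 °C; CH2=NMe2+ I− (2 equiv), −78 °C → rt; MeI, MeOH, rt; aq. NaHCO3, EtOAc, rt
Reagents that add atoms: dimethyl(methylidene)ammonium iodide, C=[N+](C)C.[I-]
Why: Mannich-type α-methylenation (enolate addition to the iminium salt, N-methylation, then Hofmann-type E1cB elimination) should install the exocyclic methylene at C15, and C1 and C2 are not enolisable so their configuration is kept.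

Step 14
Reactants: 21 α-methylene lactone with OTBS at C9
Product: 22 9-hydroxy α-methylene lactone (deacetyl target)
Conditions: HF·pyridine, pyridine, THF, 0 °C → rt
Reagents that add atoms: none
Why: Fluoride-mediated desilylation under buffered acidic conditions should cleave only the Si–O bond, sparing the base-sensitive α-methylene lactone and retaining the C9 configuration.

Step 15
Reactants: 22 9-hydroxy α-methylene lactone (deacetyl target)
Product: 23 target, (3aR,6E,9R,10E,14E,15aS)-6,10,14-trimethyl-3-methylidene-2-oxo-2,3,3a,4,5,8,9,12,13,15a-decahydrocyclotetradeca[b]furan-9-yl acetate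
Conditions: Ac2O, pyridine, DMAP (cat.), CH2Cl2, 0 °C → rt
Reagents that add atoms: acetic anhydride, CC(=O)OC(C)=O
Why: DMAP-catalysed O-acylation of the secondary allylic alcohol breaks only the O–H bond, so C9 is retained and the target results.

**Compound list**

1 | geranyl acetate, (2E)-3,7-dimethylocta-2,6-dien-1-yl acetate | CC(=O)OC/C=C(\C)CCC=C(C)C | starting material
2 | (2E,6E)-8-hydroxy-3,7-dimethylocta-2,6-dien-1-yl acetate | CC(=O)OC/C=C(\C)CC/C=C(\C)CO | intermediate
3 | (2E,6E)-3,7-dimethyl-8-oxoocta-2,6-dien-1-yl acetate | CC(=O)OC/C=C(\C)CC/C=C(\C)C=O | intermediate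
4 | allenylboronic acid pinacol ester | C=C=CB1OC(C)(C)C(C)(C)O1 | starting material
5 | (2E,6E,8R)-8-hydroxy-3,7-dimethylundeca-2,6-dien-10-yn-1-yl acetate | CC(=O)OC/C=C(\C)CC/C=C(\C)[C@H](O)CC#C | intermediate
6 | (2E,6E,8R)-8-(tert-butyldimethylsilyloxy)-3,7-dimethylundeca-2,6-dien-10-yn-1-yl acetate | CC(=O)OC/C=C(\C)CC/C=C(\C)[C@H](O[Si](C)(C)C(C)(C)C)CC#C | intermediate
7 | (2E,6E,8R)-8-(tert-butyldimethylsilyloxy)-3,7-dimethylundeca-2,6-dien-10-yn-1-ol | OC/C=C(\C)CC/C=C(\C)[C@H](O[Si](C)(C)C(C)(C)C)CC#C | intermediate
8 | (2E,6E,8R)-8-(tert-butyldimethylsilyloxy)-3,7-dimethyldodeca-2,6-dien-10-yn-1-ol | OC/C=C(\C)CC/C=C(\C)[C@H](O[Si](C)(C)C(C)(C)C)CC#CC | intermediate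
9 | (2E,6E,8R)-8-(tert-butyldimethylsilyloxy)-3,7-dimethyldodeca-2,6-dien-10-ynal | O=C/C=C(\C)CC/C=C(\C)[C@H](O[Si](C)(C)C(C)(C)C)CC#CC | intermediate
10 | (2E)-penta-2,4-dien-1-ol | OC/C=C/C=C | starting material
11 | triethyl[(2E)-penta-2,4-dien-1-yloxy]silane | CC[Si](CC)(CC)OC/C=C/C=C | intermediate
12 | triethyl{[(3Z)-5-(4,4,5,5-tetramethyl-1,3,2-dioxaborolan-2-yl)pent-3-en-1-yl]oxy}silane | CC[Si](CC)(CC)OCC/C=C\CB1OC(C)(C)C(C)(C)O1 | intermediate
13 | (3S,4R,5E,9E,11R)-11-(tert-butyldimethylsilyloxy)-6,10-dimethyl-3-[2-(triethylsilyloxy)ethyl]pentadeca-1,5,9-trien-13-yn-4-ol (3,4-syn; C1, C2, C9 of the target) | C=C[C@H](CCO[Si](CC)(CC)CC)[C@@H](O)/C=C(\C)CC/C=C(\C)[C@H](O[Si](C)(C)C(C)(C)C)CC#CC | intermediate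
14 | triisopropoxytitanium alkoxide of 13 (not isolated) | C=C[C@H](CCO[Si](CC)(CC)CC)[C@@H](O[Ti](OC(C)C)(OC(C)C)OC(C)C)/C=C(\C)CC/C=C(\C)[C@H](O[Si](C)(C)C(C)(C)C)CC#CC | intermediate
15 | titanacycle: tetravalent titanium bonded to O–C2, C14, C11 and one isopropoxide; titanacyclopentene fused to oxatitanacyclopentane and to the 14-membered ring (not isolated) | C1C2[C@H](CCO[Si](CC)(CC)CC)[C@@H](O[Ti]23OC(C)C)/C=C(\C)CC/C=C(\C)[C@H](O[Si](C)(C)C(C)(C)C)C/C3=C1\C | intermediate
16 | (3E,7E,11E)-9-(tert-butyldimethylsilyloxy)-4,8,12-trimethyl-1-[2-(triethylsilyloxy)ethyl]cyclotetradeca-3,7,11-trien-2-ol (not isolated; locants as in the overview) | C1C[C@H](CCO[Si](CC)(CC)CC)[C@@H](O)/C=C(\C)CC/C=C(\C)[C@H](O[Si](C)(C)C(C)(C)C)C/C=C1\C | intermediate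
17 | (3E,7E,11E)-9-(tert-butyldimethylsilyloxy)-1-(2-hydroxyethyl)-4,8,12-trimethylcyclotetradeca-3,7,11-trien-2-ol (locants as in the overview) | C1C[C@H](CCO)[C@@H](O)/C=C(\C)CC/C=C(\C)[C@H](O[Si](C)(C)C(C)(C)C)C/C=C1\C | intermediate
18 | trans-fused γ-lactone: the target with CH2 at C15 in place of C=CH2 and OTBS at C9 in place of OAc | C1C(=O)O[C@H]2/C=C(\C)CC/C=C(\C)[C@H](O[Si](C)(C)C(C)(C)C)C/C=C(\C)CC[C@H]12 | intermediate
19 | Mannich base: 18 with CH2NMe2 on C15 (not isolated) | CN(C)CC1C(=O)O[C@H]2/C=C(\C)CC/C=C(\C)[C@H](O[Si](C)(C)C(C)(C)C)C/C=C(\C)CC[C@H]12 | intermediate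
20 | trimethylammonium iodide of 19 (not isolated) | C[N+](C)(C)CC1C(=O)O[C@H]2/C=C(\C)CC/C=C(\C)[C@H](O[Si](C)(C)C(C)(C)C)C/C=C(\C)CC[C@H]12.[I-] | intermediate
21 | α-methylene lactone: the target with OTBS at C9 in place of OAc | C=C1C(=O)O[C@H]2/C=C(\C)CC/C=C(\C)[C@H](O[Si](C)(C)C(C)(C)C)C/C=C(\C)CC[C@H]12 | intermediate
22 | 9-hydroxy α-methylene lactone (deacetyl target) | C=C1C(=O)O[C@H]2/C=C(\C)CC/C=C(\C)[C@H](O)C/C=C(\C)CC[C@H]12 | intermediate
23 | (3aR,6E,9R,10E,14E,15aS)-6,10,14-trimethyl-3-methylidene-2-oxo-2,3,3a,4,5,8,9,12,13,15a-decahydrocyclotetradeca[b]furan-9-yl acetate (CNP0129197.1) | C=C1C(=O)O[C@H]2/C=C(\C)CC/C=C(\C)[C@H](OC(C)=O)C/C=C(\C)CC[C@H]12 | target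

**Step count and risks**

Total step count: 15. Longest linear sequence: 13 steps (steps 1–7 and 10–15).

Risk 1, step 11 (proposed new method). The tethered low-valent titanium may couple two molecules instead of closing the ring. The alkene may also insert at C11 instead of C12, which would close a 13-membered ring with an exocyclic ethylidene. The allylic C2–O bond may be transposed, or the low-valent species may form incompletely at high dilution. The fallback uses known chemistry, sets out from 8 and comes back at 17. Hydrozirconation of 8 with Cp2Zr(H)Cl (3 equiv, THF, rt; equilibration places zirconium on the methyl-bearing carbon) followed by I2 should give the (E)-alkenyl iodide F1. MnO2 oxidation gives the enal F2, and allylboration with 12 under the conditions of step 10 gives the syn alcohol F3. 9-BBN-H (THF, rt) should hydroborate only the vinyl group to the primary alkylborane F4, which is not isolated. An intramolecular B-alkyl Suzuki–Miyaura coupling (Pd(dppf)Cl2, AsPh3, Cs2CO3, DMF–THF–H2O, high dilution) then forms the same C12–C13 bond and gives 16, and AcOH–THF–H2O converts 16 into 17.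

Risk 2, step 10. Enantiofacial control by the acid catalyst may be poor with the β,β-disubstituted enal and the hindered (Z)-boronate, so that the C1/C2 pair forms in both senses relative to C9, or the addition may be too slow. The fallback sets out from 9 (with 12) and comes back at 13. The uncatalysed allylboration (toluene, rt → 40 °C) remains syn-selective because of the closed transition state and should give 13 together with its C1,C2-bis-epimer F5. Sharpless kinetic resolution of this mixture of secondary allylic alcohols (Ti(OiPr)4, L-(+)-diisopropyl tartrate, t-BuOOH, 4 Å MS, CH2Cl2, −20 °C) should epoxidise the C3=C4 bond of F5 much faster, giving the erythro epoxy alcohol F6, and leave 13 for chromatographic separation.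

Risk 3, step 3. The α-branched enal may react slowly or with low enantioselectivity, and regiocontrol may erode toward the allenyl carbinol. The fallback sets out from 3 and comes back at 5. Barbier propargylation (Zn, propargyl bromide, THF–aq. NH4Cl) should give the racemic alcohol F7. Oxidation with DMP (the triacetoxy periodinane, buffered with NaHCO3, CH2Cl2) gives the alkynyl enone F8. Corey–Bakshi–Shibata reduction ((S)-B-methyl oxazaborolidine, catecholborane, toluene, −78 °C), with the alkenyl group as the large substituent, should return 5 with the 8R configuration.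

**Further compounds**

F1 | step 11 | (2E,6E,8R,10E)-8-(tert-butyldimethylsilyloxy)-11-iodo-3,7-dimethyldodeca-2,6,10-trien-1-ol | OC/C=C(\C)CC/C=C(\C)[C@H](O[Si](C)(C)C(C)(C)C)C/C=C(\C)I
F2 | step 11 | (2E,6E,8R,10E)-8-(tert-butyldimethylsilyloxy)-11-iodo-3,7-dimethyldodeca-2,6,10-trienal | O=C/C=C(\C)CC/C=C(\C)[C@H](O[Si](C)(C)C(C)(C)C)C/C=C(\C)I
F3 | step 11 | (3S,4R,5E,9E,11R,13E)-11-(tert-butyldimethylsilyloxy)-14-iodo-6,10-dimethyl-3-[2-(triethylsilyloxy)ethyl]pentadeca-1,5,9,13-tetraen-4-ol | C=C[C@H](CCO[Si](CC)(CC)CC)[C@@H](O)/C=C(\C)CC/C=C(\C)[C@H](O[Si](C)(C)C(C)(C)C)C/C=C(\C)I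
F4 | step 11 | B-alkyl-9-borabicyclo[3.3.1]nonane from F3, boron on the former terminal vinyl carbon C13 (not isolated) | C(CB1C2CCCC1CCC2)[C@H](CCO[Si](CC)(CC)CC)[C@@H](O)/C=C(\C)CC/C=C(\C)[C@H](O[Si](C)(C)C(C)(C)C)C/C=C(\C)I
F5 | step 10 | (3R,4S,5E,9E,11R)-11-(tert-butyldimethylsilyloxy)-6,10-dimethyl-3-[2-(triethylsilyloxy)ethyl]pentadeca-1,5,9-trien-13-yn-4-ol (C1,C2-bis-epimer of 13) | C=C[C@@H](CCO[Si](CC)(CC)CC)[C@H](O)/C=C(\C)CC/C=C(\C)[C@H](O[Si](C)(C)C(C)(C)C)CC#CC
F6 | step 10 | erythro 5,6-epoxy alcohol of F5 (epoxide on the former C3=C4 bond of the overview numbering) | C=C[C@@H](CCO[Si](CC)(CC)CC)[C@H](O)[C@@H]1O[C@@]1(C)CC/C=C(\C)[C@H](O[Si](C)(C)C(C)(C)C)CC#CC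
F7 | step 3 | (2E,6E)-8-hydroxy-3,7-dimethylundeca-2,6-dien-10-yn-1-yl acetate, racemic at C8 | CC(=O)OC/C=C(\C)CC/C=C(\C)C(O)CC#C
F8 | step 3 | (2E,6E)-3,7-dimethyl-8-oxoundeca-2,6-dien-10-yn-1-yl acetate | CC(=O)OC/C=C(\C)CC/C=C(\C)C(=O)CC#C
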